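**Plan**
Cuts, in retrosynthetic order: C2''–C1''' (ring B'' taken off a chromone); O1''–C2'', C2''–C3'' and C4''–C4a'' (ring C'' back to an aryl iodide); C5''–C6'' and C7''–C8'' (ring A''); C3–C6'' (alkyne taken off a 3-iodoflavone); O1–C2 and C2–C3 (flavone ring C).
Forward: flavone ring C is closed between purchased rings A and B. A two-carbon alkyne (the future C6'' and C7'') is coupled to C3 and oxidised to its silyl ynol ether. Ring A'' is annulated onto it, ring C'' is closed as a chromone, and ring B'' is added last.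
Enabling feature: ring A'' is a phloroglucinol whose C6'', the carbon bonded to flavone C3, stands between the oxygenated C5'' and C7'' and para to the oxygenated C8a''. That is the substitution print left when an ynol ether C6''≡C7''–O is inserted into a 3-alkoxy vinylketene made of C5'', C8'', C8a'' and C4a''.
The annulation delivers the future O1'' with a label of its own (PMB ether, para to C6''), so the 6''-linkage is settled there. O5'' and O7'' are then made alike, and either free CH can serve as C4a''.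
Stereochemistry: C2'' is the only stereocentre. It is set as (R) by the chiral bisphosphine in a rhodium-catalysed 1,4-addition and afterwards sees only neutral hydrogenolysis.

Key step: step 9

Assumption: the target structure defines C2'' only; the hindered C3–C6'' axis bears no descriptor, so rotamers or atropisomers about it are counted as one compound at every stage.
Notation: plain and single-primed locants belong to the flavone, double- and triple-primed ones to the flavanone; Fl = 5-(benzyloxy)-7-methoxy-2-(4-methoxyphenyl)-4-oxo-4H-chromen-3-yl; PMB = 4-methoxybenzyl; TIPS = triisopropylsilyl.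

**Step 1**
Reactants: 1 1-(2,6-dihydroxy-4-methoxyphenyl)ethanone; 2 4-methoxybenzoyl chloride
Product: 3 1-(2,6-dihydroxy-4-methoxyphenyl)-3-(4-methoxyphenyl)propane-1,3-dione
Conditions: LiN(SiMe3)2 (4.2 equiv), THF, −78 to −10 °C; then 2, −78 °C to rt; aq HCl
Reagents that add atoms: none
Why: With every acidic proton removed, the ketone enolate carbon is the most reactive site of the polyanion, so the acid chloride is taken up at carbon in a crossed Claisen acylation that reaches the Baker–Venkataraman diketone without the ester detour.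

**Step 2**
Reactants: 3 1-(2,6-dihydroxy-4-methoxyphenyl)-3-(4-methoxyphenyl)propane-1,3-dione
Product: 4 5-hydroxy-7-methoxy-2-(4-methoxyphenyl)-4H-chromen-4-one
Conditions: AcOH, H2SO4 (cat.), 95 °C
Reagents that add atoms: none
Why: Acid-catalysed cyclodehydration of a 2-hydroxyaryl 1,3-diketone, the closing stage of the Baker–Venkataraman flavone synthesis, forms O1–C2 and ring C, and since the two phenols are equivalent only one flavone can result.

**Step 3**
Reactants: 4 5-hydroxy-7-methoxy-2-(4-methoxyphenyl)-4H-chromen-4-one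
Product: 5 5-(benzyloxy)-7-methoxy-2-(4-methoxyphenyl)-4H-chromen-4-one
Conditions: BnBr, K2CO3, DMF, 70 °C
Reagents that add atoms: benzyl bromide, BrCc1ccccc1
Why: Williamson etherification of the chelated 5-OH is slow, but it is the only acidic site, so warming in DMF suffices, and the benzyl group shields it from the strong bases of steps 4 and 7.

**Step 4**
Reactants: 5 5-(benzyloxy)-7-methoxy-2-(4-methoxyphenyl)-4H-chromen-4-one
Product: 7 5-(benzyloxy)-3-iodo-7-methoxy-2-(4-methoxyphenyl)-4H-chromen-4-one, via 3-lithioflavone 6 (not isolated)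
Conditions: LiN(i-Pr)2, THF, −78 °C; then I2, −78 °C
Reagents that add atoms: iodine, [I][I]
Why: Directed lithiation at C3, the only vinylic C–H and the one next to the coordinating carbonyl, followed by iodinolysis places the halogen where electrophilic iodination of a flavone with so electron-rich a ring A could not be relied on to place it.

**Step 5**
Reactants: 7 5-(benzyloxy)-3-iodo-7-methoxy-2-(4-methoxyphenyl)-4H-chromen-4-one; 8 ethynyltrimethylsilane
Product: 9 5-(benzyloxy)-7-methoxy-2-(4-methoxyphenyl)-3-[(trimethylsilyl)ethynyl]-4H-chromen-4-one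
Conditions: PdCl2(PPh3)2 (cat.), CuI (cat.), Et3N, DMF, 50 °C
Reagents that add atoms: none
Why: Sonogashira coupling, routine for 3-iodochromones, attaches the two carbons that become C6'' and C7'', and a tertiary amine base avoids opening of the pyrone ring.

**Step 6**
Reactants: 9 5-(benzyloxy)-7-methoxy-2-(4-methoxyphenyl)-3-[(trimethylsilyl)ethynyl]-4H-chromen-4-one
Product: 10 5-(benzyloxy)-3-ethynyl-7-methoxy-2-(4-methoxyphenyl)-4H-chromen-4-one
Conditions: K2CO3 (cat.), MeOH–CH2Cl2, 0 °C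
Reagents that add atoms: none
Why: Base-catalysed protiodesilylation of an alkynylsilane by methanol is fast at 0 °C, where the 2-aryl-substituted pyrone ring is not attacked.

**Step 7**
Reactants: 10 5-(benzyloxy)-3-ethynyl-7-methoxy-2-(4-methoxyphenyl)-4H-chromen-4-one
Product: 13 5-(benzyloxy)-7-methoxy-2-(4-methoxyphenyl)-3-{[(triisopropylsilyl)oxy]ethynyl}-4H-chromen-4-one, via lithium acetylide 11 (not isolated), via lithium ynolate 12 (not isolated)
Conditions: LiN(SiMe3)2, THF, −78 °C; LiOOt-Bu (t-BuOOH + LiN(SiMe3)2, THF, −78 °C), −78 to 0 °C; TIPSOTf, −78 to 0 °C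
Reagents that add atoms: tert-butyl hydroperoxide, CC(C)(C)OO; triisopropylsilyl trifluoromethanesulfonate, CC(C)[Si](OS(=O)(=O)C(F)(F)F)(C(C)C)C(C)C
Why: Oxenoid oxygen transfer from LiOOt-Bu to a lithium acetylide gives the ynolate, which the hard and bulky silyl triflate traps on oxygen; this is the usual route from aryl acetylenes to TIPS ynol ethers, and the amide base does not add to the flavone carbonyl.

**Step 8**
Reactants: 14 3-ethoxycyclobut-2-en-1-one; 15 (4-methoxyphenyl)methanol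
Product: 16 3-[(4-methoxybenzyl)oxy]cyclobut-2-en-1-one
Conditions: pyridinium p-toluenesulfonate (cat.), 5 Å molecular sieves, toluene, 40 °C
Reagents that add atoms: none
Why: Acid-catalysed transetherification of a vinylogous ester by addition–elimination at C3, the pathway by which dilute acid hydrolyses 14, is pulled forward by uptake of ethanol and is run at 40 °C so that the four-membered ring stays closed.

**Step 9**
Reactants: 13 5-(benzyloxy)-7-methoxy-2-(4-methoxyphenyl)-3-{[(triisopropylsilyl)oxy]ethynyl}-4H-chromen-4-one; 16 3-[(4-methoxybenzyl)oxy]cyclobut-2-en-1-one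
Product: 21 5-(benzyloxy)-3-{2-hydroxy-4-[(4-methoxybenzyl)oxy]-6-[(triisopropylsilyl)oxy]phenyl}-7-methoxy-2-(4-methoxyphenyl)-4H-chromen-4-one, via vinylketene 17 (not isolated), via vinylcyclobutenone 18 (not isolated), via dienylketene 19 (not isolated), via cyclohexadienone 20 (not isolated)
Conditions: toluene, 80 then 110 °C, sealed tube, Ar; 16 (1.5 equiv) added in portions
Reagents that add atoms: none
Why: Heating opens 16 by four-electron electrocyclic ring opening to the 3-alkoxy vinylketene 17, and the electron-rich alkyne carbon of 13 that carries the flavone (C6'') attacks the ketene carbonyl carbon (C5'') in a [2+2] cycloaddition that also joins C7'' to C8'' and gives 18. A second four-electron opening cleaves C5''–C8'' of 18 to the dienylketene 19, whose six-electron electrocyclisation re-forms the C4a''–C5'' bond lost in the first opening and so closes the six-membered carbocycle ring A'' as dienone 20, which tautomerises to phenol 21. The closest known reaction is the Danheiser benzannulation of cyclobutenones with trialkylsiloxyalkynes, applied here to a donor-substituted cyclobutenone and a heteroaryl ynol ether. No lasting stereocentre is formed, since the sp3 carbon of 18 disappears on aromatisation. The step needs a single orientation in the [2+2] event, and the push of the siloxy oxygen makes C6'' the only nucleophilic alkyne carbon, so C6'' ends between the new hydroxyl and the siloxy carbon with the PMB ether para to it. It also needs the ketene to meet the alkyne before it meets itself or the product phenol, which portionwise addition of 16 and the crowding of that phenol by the flavone should secure.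

**Step 10**
Reactants: 21 5-(benzyloxy)-3-{2-hydroxy-4-[(4-methoxybenzyl)oxy]-6-[(triisopropylsilyl)oxy]phenyl}-7-methoxy-2-(4-methoxyphenyl)-4H-chromen-4-one
Product: 22 5-(benzyloxy)-3-{2,6-bis(benzyloxy)-4-[(4-methoxybenzyl)oxy]phenyl}-7-methoxy-2-(4-methoxyphenyl)-4H-chromen-4-one
Conditions: CsF, K2CO3, BnBr, DMF, rt to 50 °C
Reagents that add atoms: benzyl bromide, BrCc1ccccc1
Why: Fluoride cleaves the aryl silyl ether and both phenoxides are benzylated in the same flask (desilylative Williamson etherification), which makes the two oxygens flanking C6'' alike and leaves the PMB ether on the future O1'' as the only acid-labile group.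

**Step 11**
Reactants: 22 5-(benzyloxy)-3-{2,6-bis(benzyloxy)-4-[(4-methoxybenzyl)oxy]phenyl}-7-methoxy-2-(4-methoxyphenyl)-4H-chromen-4-one
Product: 23 5-(benzyloxy)-3-{2,6-bis(benzyloxy)-3-iodo-4-[(4-methoxybenzyl)oxy]phenyl}-7-methoxy-2-(4-methoxyphenyl)-4H-chromen-4-one
Conditions: NIS (1.0 equiv), MeCN–CH2Cl2, 0 °C, dark
Reagents that add atoms: N-iodosuccinimide, O=C1CCC(=O)N1I
Why: In this electrophilic aromatic iodination ring A'' is a 1,3,5-trialkoxybenzene, far more nucleophilic than any other ring, and its two free CH positions are constitutionally equivalent, so one equivalent of NIS can give only one constitution and the iodinated carbon is C4a'' from here on (until this step the labels 5''/7'' and 4a''/8'' are interchangeable).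

**Step 12**
Reactants: 23 5-(benzyloxy)-3-{2,6-bis(benzyloxy)-3-iodo-4-[(4-methoxybenzyl)oxy]phenyl}-7-methoxy-2-(4-methoxyphenyl)-4H-chromen-4-one; 24 tributyl(1-ethoxyvinyl)stannane
Product: 25 5-(benzyloxy)-3-{2,6-bis(benzyloxy)-3-(1-ethoxyvinyl)-4-[(4-methoxybenzyl)oxy]phenyl}-7-methoxy-2-(4-methoxyphenyl)-4H-chromen-4-one
Conditions: Pd(PPh3)4 (cat.), CuI (cat.), CsF, DMF, 50 °C; filtration through Et3N-deactivated silica
Reagents that add atoms: none
Why: Stille coupling with an acetyl-anion equivalent, accelerated by CuI and fluoride for the di-ortho-substituted iodide, forms C4''–C4a'' under neutral conditions that spare all four benzylic ethers, which a Lewis-acid Fries or Friedel–Crafts acylation would endanger.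

**Step 13**
Reactants: 25 5-(benzyloxy)-3-{2,6-bis(benzyloxy)-3-(1-ethoxyvinyl)-4-[(4-methoxybenzyl)oxy]phenyl}-7-methoxy-2-(4-methoxyphenyl)-4H-chromen-4-one
Product: 26 3-[3-acetyl-2,6-bis(benzyloxy)-4-hydroxyphenyl]-5-(benzyloxy)-7-methoxy-2-(4-methoxyphenyl)-4H-chromen-4-one
Conditions: CF3CO2H (10 vol%), H2O, 1,3-dimethoxybenzene, CH2Cl2, 0 °C
Reagents that add atoms: water, O
Why: Aqueous acid hydrolyses the enol ether to the methyl ketone and cleaves the PMB ether by SN1 solvolysis, the cation being caught by 1,3-dimethoxybenzene, while plain benzyl ethers are inert, so only the oxygen para to C6'' is set free on a ring that the acetyl group has by now deactivated.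

**Step 14**
Reactants: 26 3-[3-acetyl-2,6-bis(benzyloxy)-4-hydroxyphenyl]-5-(benzyloxy)-7-methoxy-2-(4-methoxyphenyl)-4H-chromen-4-one; 27 N,N-dimethylformamide dimethyl acetal
Product: 29 5,7-bis(benzyloxy)-6-[5-(benzyloxy)-7-methoxy-2-(4-methoxyphenyl)-4-oxo-4H-chromen-3-yl]-4H-chromen-4-one, via enaminone 28 (not isolated)
Conditions: toluene, 100 °C; then HCl (conc.), CH2Cl2, rt
Reagents that add atoms: none
Why: Condensation of the methyl ketone with the amide acetal gives the enaminone, and on acidification the one free phenol displaces dimethylamine by addition–elimination (enaminone route to chromones, 6-endo closure of ring C''), which fixes the 6''-linked and excludes the 8''-linked constitution.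

**Step 15**
Reactants: 29 5,7-bis(benzyloxy)-6-[5-(benzyloxy)-7-methoxy-2-(4-methoxyphenyl)-4-oxo-4H-chromen-3-yl]-4H-chromen-4-one; 30 [4-(benzyloxy)phenyl]boronic acid
Product: 31 (2R)-5,7-bis(benzyloxy)-2-[4-(benzyloxy)phenyl]-6-[5-(benzyloxy)-7-methoxy-2-(4-methoxyphenyl)-4-oxo-4H-chromen-3-yl]-2,3-dihydro-4H-chromen-4-one
Conditions: [Rh(OH)(cod)]2 (cat.), (R)-MeO-F12-BIPHEP [(R)-2,2'-bis{bis(3,4,5-trifluorophenyl)phosphino}-6,6'-dimethoxybiphenyl], toluene–H2O, 25 °C
Reagents that add atoms: none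
Why: The rhodium-catalysed asymmetric 1,4-addition of an arylboronic acid (Hayashi–Miyaura reaction), known for 5,7-dioxygenated chromones, brings ring B'' to C2''; the (R)-bisphosphine shields one face of the bound enone so that, by the quadrant model valid for cyclic enones, the aryl group should enter to give (2''R), and the tetrasubstituted C2=C3 bond of the flavone cannot insert.

**Step 16**
Reactants: 31 (2R)-5,7-bis(benzyloxy)-2-[4-(benzyloxy)phenyl]-6-[5-(benzyloxy)-7-methoxy-2-(4-methoxyphenyl)-4-oxo-4H-chromen-3-yl]-2,3-dihydro-4H-chromen-4-one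
Product: 32 (2R)-5,7-dihydroxy-6-[5-hydroxy-7-methoxy-2-(4-methoxyphenyl)-4-oxo-4H-chromen-3-yl]-2-(4-hydroxyphenyl)-2,3-dihydro-4H-chromen-4-one (CNP0292254.1)
Conditions: H2 (1 atm), Pd/C, EtOAc–THF, rt
Reagents that add atoms: none
Why: Hydrogenolysis of the four aryl benzyl ethers is neutral, so neither retro-oxa-Michael racemisation at C2'' nor Wessely–Moser 6''/8'' isomerisation can set in, and the tetrasubstituted flavone alkene and both ketones should stay untouched at one atmosphere.

**Compound list**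
1 | 1-(2,6-dihydroxy-4-methoxyphenyl)ethanone | CC(=O)c1c(O)cc(OC)cc1O | starting material
2 | 4-methoxybenzoyl chloride | COc1ccc(C(=O)Cl)cc1 | starting material
3 | 1-(2,6-dihydroxy-4-methoxyphenyl)-3-(4-methoxyphenyl)propane-1,3-dione | COc1ccc(C(=O)CC(=O)c2c(O)cc(OC)cc2O)cc1 | intermediate
4 | 5-hydroxy-7-methoxy-2-(4-methoxyphenyl)-4H-chromen-4-one | COc1ccc(-c2oc3cc(OC)cc(O)c3c(=O)c2)cc1 | intermediate
5 | 5-(benzyloxy)-7-methoxy-2-(4-methoxyphenyl)-4H-chromen-4-one | COc1ccc(-c2oc3cc(OC)cc(OCc4ccccc4)c3c(=O)c2)cc1 | intermediate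
6 | 3-lithio derivative of 5 (Fl–Li) | COc1ccc(-c2oc3cc(OC)cc(OCc4ccccc4)c3c(=O)c2[Li])cc1 | intermediate
7 | 5-(benzyloxy)-3-iodo-7-methoxy-2-(4-methoxyphenyl)-4H-chromen-4-one (Fl–I) | COc1ccc(-c2oc3cc(OC)cc(OCc4ccccc4)c3c(=O)c2I)cc1 | intermediate
8 | ethynyltrimethylsilane | C#C[Si](C)(C)C | starting material
9 | 5-(benzyloxy)-7-methoxy-2-(4-methoxyphenyl)-3-[(trimethylsilyl)ethynyl]-4H-chromen-4-one | COc1ccc(-c2oc3cc(OC)cc(OCc4ccccc4)c3c(=O)c2C#C[Si](C)(C)C)cc1 | intermediate
10 | 5-(benzyloxy)-3-ethynyl-7-methoxy-2-(4-methoxyphenyl)-4H-chromen-4-one | COc1ccc(-c2oc3cc(OC)cc(OCc4ccccc4)c3c(=O)c2C#C)cc1 | intermediate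
11 | lithium acetylide of 10 (Fl–C≡C–Li) | COc1ccc(-c2oc3cc(OC)cc(OCc4ccccc4)c3c(=O)c2C#C[Li])cc1 | intermediate
12 | lithium 2-Fl-ethynolate (Fl–C≡C–OLi) | COc1ccc(-c2oc3cc(OC)cc(OCc4ccccc4)c3c(=O)c2C#CO[Li])cc1 | intermediate
13 | 5-(benzyloxy)-7-methoxy-2-(4-methoxyphenyl)-3-{[(triisopropylsilyl)oxy]ethynyl}-4H-chromen-4-one | COc1ccc(-c2oc3cc(OC)cc(OCc4ccccc4)c3c(=O)c2C#CO[Si](C(C)C)(C(C)C)C(C)C)cc1 | intermediate
14 | 3-ethoxycyclobut-2-en-1-one | CCOC1=CC(=O)C1 | starting material
15 | (4-methoxyphenyl)methanol | COc1ccc(CO)cc1 | starting material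
16 | 3-[(4-methoxybenzyl)oxy]cyclobut-2-en-1-one | COc1ccc(COC2=CC(=O)C2)cc1 | intermediate
17 | 3-[(4-methoxybenzyl)oxy]buta-1,3-dien-1-one (vinylketene) | C=C(OCc1ccc(OC)cc1)C=C=O | intermediate
18 | 2-Fl-4-{1-[(4-methoxybenzyl)oxy]vinyl}-3-[(triisopropylsilyl)oxy]cyclobut-2-en-1-one (racemic at C4) | COc1ccc(-c2oc3cc(OC)cc(OCc4ccccc4)c3c(=O)c2C2=C(O[Si](C(C)C)(C(C)C)C(C)C)C(C(=C)OCc3ccc(OC)cc3)C2=O)cc1 | intermediate
19 | 2-Fl-5-[(4-methoxybenzyl)oxy]-3-[(triisopropylsilyl)oxy]hexa-1,3,5-trien-1-one, ketene carbon chain and vinyl group cis on C3=C4 | COc1ccc(-c2oc3cc(OC)cc(OCc4ccccc4)c3c(=O)c2C(=C=O)/C(O[Si](C(C)C)(C(C)C)C(C)C)=C\C(=C)OCc2ccc(OC)cc2)cc1 | intermediate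
20 | 2-Fl-5-[(4-methoxybenzyl)oxy]-3-[(triisopropylsilyl)oxy]cyclohexa-2,4-dien-1-one | COc1ccc(-c2oc3cc(OC)cc(OCc4ccccc4)c3c(=O)c2C2=C(O[Si](C(C)C)(C(C)C)C(C)C)C=C(OCc3ccc(OC)cc3)CC2=O)cc1 | intermediate
21 | 5-(benzyloxy)-3-{2-hydroxy-4-[(4-methoxybenzyl)oxy]-6-[(triisopropylsilyl)oxy]phenyl}-7-methoxy-2-(4-methoxyphenyl)-4H-chromen-4-one | COc1ccc(-c2oc3cc(OC)cc(OCc4ccccc4)c3c(=O)c2-c2c(O)cc(OCc3ccc(OC)cc3)cc2O[Si](C(C)C)(C(C)C)C(C)C)cc1 | intermediate
22 | 5-(benzyloxy)-3-{2,6-bis(benzyloxy)-4-[(4-methoxybenzyl)oxy]phenyl}-7-methoxy-2-(4-methoxyphenyl)-4H-chromen-4-one | COc1ccc(-c2oc3cc(OC)cc(OCc4ccccc4)c3c(=O)c2-c2c(OCc3ccccc3)cc(OCc3ccc(OC)cc3)cc2OCc2ccccc2)cc1 | intermediate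
23 | 5-(benzyloxy)-3-{2,6-bis(benzyloxy)-3-iodo-4-[(4-methoxybenzyl)oxy]phenyl}-7-methoxy-2-(4-methoxyphenyl)-4H-chromen-4-one | COc1ccc(-c2oc3cc(OC)cc(OCc4ccccc4)c3c(=O)c2-c2c(OCc3ccccc3)cc(OCc3ccc(OC)cc3)c(I)c2OCc2ccccc2)cc1 | intermediate
24 | tributyl(1-ethoxyvinyl)stannane | C=C(OCC)[Sn](CCCC)(CCCC)CCCC | starting material
25 | 5-(benzyloxy)-3-{2,6-bis(benzyloxy)-3-(1-ethoxyvinyl)-4-[(4-methoxybenzyl)oxy]phenyl}-7-methoxy-2-(4-methoxyphenyl)-4H-chromen-4-one | COc1ccc(-c2oc3cc(OC)cc(OCc4ccccc4)c3c(=O)c2-c2c(OCc3ccccc3)cc(OCc3ccc(OC)cc3)c(C(=C)OCC)c2OCc2ccccc2)cc1 | intermediate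
26 | 3-[3-acetyl-2,6-bis(benzyloxy)-4-hydroxyphenyl]-5-(benzyloxy)-7-methoxy-2-(4-methoxyphenyl)-4H-chromen-4-one | COc1ccc(-c2oc3cc(OC)cc(OCc4ccccc4)c3c(=O)c2-c2c(OCc3ccccc3)cc(O)c(C(C)=O)c2OCc2ccccc2)cc1 | intermediate
27 | N,N-dimethylformamide dimethyl acetal | COC(OC)N(C)C | starting material
28 | 3-{2,6-bis(benzyloxy)-3-[(E)-3-(dimethylamino)acryloyl]-4-hydroxyphenyl}-5-(benzyloxy)-7-methoxy-2-(4-methoxyphenyl)-4H-chromen-4-one | COc1ccc(-c2oc3cc(OC)cc(OCc4ccccc4)c3c(=O)c2-c2c(OCc3ccccc3)cc(O)c(C(=O)/C=C/N(C)C)c2OCc2ccccc2)cc1 | intermediate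
29 | 5,7-bis(benzyloxy)-6-[5-(benzyloxy)-7-methoxy-2-(4-methoxyphenyl)-4-oxo-4H-chromen-3-yl]-4H-chromen-4-one | COc1ccc(-c2oc3cc(OC)cc(OCc4ccccc4)c3c(=O)c2-c2c(OCc3ccccc3)cc3occc(=O)c3c2OCc2ccccc2)cc1 | intermediate
30 | [4-(benzyloxy)phenyl]boronic acid | OB(O)c1ccc(OCc2ccccc2)cc1 | starting material
31 | (2R)-5,7-bis(benzyloxy)-2-[4-(benzyloxy)phenyl]-6-[5-(benzyloxy)-7-methoxy-2-(4-methoxyphenyl)-4-oxo-4H-chromen-3-yl]-2,3-dihydro-4H-chromen-4-one | COc1ccc(-c2oc3cc(OC)cc(OCc4ccccc4)c3c(=O)c2-c2c(OCc3ccccc3)cc3c(c2OCc2ccccc2)C(=O)C[C@H](c2ccc(OCc4ccccc4)cc2)O3)cc1 | intermediate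
32 | (2R)-5,7-dihydroxy-6-[5-hydroxy-7-methoxy-2-(4-methoxyphenyl)-4-oxo-4H-chromen-3-yl]-2-(4-hydroxyphenyl)-2,3-dihydro-4H-chromen-4-one | COc1ccc(-c2oc3cc(OC)cc(O)c3c(=O)c2-c2c(O)cc3c(c2O)C(=O)C[C@H](c2ccc(O)cc2)O3)cc1 | target

**Step count**
Total step count: 16. Longest linear sequence: 15 steps (steps 1–7 and 9–16; step 8 is a one-step branch).

**Steps most likely to fail**

Step 9. The donor-stabilised cyclobutenone may open too slowly. The vinylketene may also be lost to self-condensation or to acylation of the product phenol before the crowded alkyne captures it.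
- The fallback sets out from 7 and comes back at 29. Ring A'' is bought as part of a chromone instead of being built.
- Commercial 5,7-dihydroxychromone is benzylated at its non-chelated hydroxyl (BnBr, K2CO3, acetone) to 7-(benzyloxy)-5-hydroxy-4H-chromen-4-one F1.
- Iodination ortho to the free 5-OH with benzyltrimethylammonium dichloroiodate and CaCO3 gives 7-(benzyloxy)-5-hydroxy-6-iodo-4H-chromen-4-one F2.
- A second benzylation gives 5,7-bis(benzyloxy)-6-iodo-4H-chromen-4-one F3.
- Miyaura borylation (B2pin2, PdCl2(dppf), KOAc, dioxane) gives 5,7-bis(benzyloxy)-6-(4,4,5,5-tetramethyl-1,3,2-dioxaborolan-2-yl)-4H-chromen-4-one F4.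
- Suzuki–Miyaura coupling of F4 with 7 (Pd(OAc)2, SPhos, K3PO4, toluene–H2O) should then give 29 and bypass steps 5–14. The price is a hindered biaryl coupling.

Step 7. The peroxide or the amide base may attack the pyrone ring, oxygen transfer to the acetylide may stay incomplete, or the ynolate may be protonated before silylation.
- The fallback sets out from 7 and comes back at 13 through the same ynolate 12. The oxygen is taken from an ester instead of a peroxide.
- Palladium-catalysed methoxycarbonylation (Pd(OAc)2, dppf, CO, MeOH, Et3N) gives methyl 5-(benzyloxy)-7-methoxy-2-(4-methoxyphenyl)-4-oxo-4H-chromene-3-carboxylate F5.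
- Kowalski homologation with LiCHBr2 (from CH2Br2 and lithium 2,2,6,6-tetramethylpiperidide, −90 °C) leads to the enolate of 5-(benzyloxy)-3-(dibromoacetyl)-7-methoxy-2-(4-methoxyphenyl)-4H-chromen-4-one F6.
- Bromine–lithium exchange with n-BuLi triggers the 1,2-shift of the flavonyl group to 12, which is silylated as before.

Step 15. Insertion into the congested, poorly soluble chromone may be slow. Protodeboronation may overtake it, or β-elimination of phenoxide from the rhodium enolate may open ring C'' and erode the enantiomeric purity.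
- The fallback sets out from 26 and comes back at 31. It replaces asymmetric addition by kinetic resolution.
- Claisen–Schmidt condensation with commercial 4-(benzyloxy)benzaldehyde (KOH, EtOH–THF) gives 3-{2,6-bis(benzyloxy)-3-[(E)-3-(4-benzyloxyphenyl)acryloyl]-4-hydroxyphenyl}-5-(benzyloxy)-7-methoxy-2-(4-methoxyphenyl)-4H-chromen-4-one F7.
- NaOAc in hot EtOH closes it to the racemic form of 31 F8.
- Transfer hydrogenation with [Cp*RhCl((S,S)-TsDPEN)] and HCO2H–Et3N in EtOAc should reduce the (2S) antipode faster, to the cis alcohol (2S,4S)-5,7-bis(benzyloxy)-2-[4-(benzyloxy)phenyl]-6-Fl-chroman-4-ol F9. The unreacted (2R)-ketone 31 is then recovered by chromatography.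

**Further compounds**
F1 | step 9 | 7-(benzyloxy)-5-hydroxy-4H-chromen-4-one | O=c1ccoc2cc(OCc3ccccc3)cc(O)c12
F2 | step 9 | 7-(benzyloxy)-5-hydroxy-6-iodo-4H-chromen-4-one | O=c1ccoc2cc(OCc3ccccc3)c(I)c(O)c12
F3 | step 9 | 5,7-bis(benzyloxy)-6-iodo-4H-chromen-4-one | O=c1ccoc2cc(OCc3ccccc3)c(I)c(OCc3ccccc3)c12
F4 | step 9 | 5,7-bis(benzyloxy)-6-(4,4,5,5-tetramethyl-1,3,2-dioxaborolan-2-yl)-4H-chromen-4-one | CC1(C)OB(OC1(C)C)c1c(OCc2ccccc2)cc2occc(=O)c2c1OCc1ccccc1
F5 | step 7 | methyl 5-(benzyloxy)-7-methoxy-2-(4-methoxyphenyl)-4-oxo-4H-chromene-3-carboxylate | COC(=O)c1c(-c2ccc(OC)cc2)oc2cc(OC)cc(OCc3ccccc3)c2c1=O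
F6 | step 7 | 5-(benzyloxy)-3-(dibromoacetyl)-7-methoxy-2-(4-methoxyphenyl)-4H-chromen-4-one | COc1ccc(-c2oc3cc(OC)cc(OCc4ccccc4)c3c(=O)c2C(=O)C(Br)Br)cc1
F7 | step 15 | 3-{2,6-bis(benzyloxy)-3-[(E)-3-(4-benzyloxyphenyl)acryloyl]-4-hydroxyphenyl}-5-(benzyloxy)-7-methoxy-2-(4-methoxyphenyl)-4H-chromen-4-one | COc1ccc(-c2oc3cc(OC)cc(OCc4ccccc4)c3c(=O)c2-c2c(OCc3ccccc3)cc(O)c(C(=O)/C=C/c3ccc(OCc4ccccc4)cc3)c2OCc2ccccc2)cc1
F8 | step 15 | racemic 5,7-bis(benzyloxy)-2-[4-(benzyloxy)phenyl]-6-Fl-2,3-dihydro-4H-chromen-4-one | COc1ccc(-c2oc3cc(OC)cc(OCc4ccccc4)c3c(=O)c2-c2c(OCc3ccccc3)cc3c(c2OCc2ccccc2)C(=O)CC(c2ccc(OCc4ccccc4)cc2)O3)cc1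
F9 | step 15 | (2S,4S)-5,7-bis(benzyloxy)-2-[4-(benzyloxy)phenyl]-6-Fl-chroman-4-ol | COc1ccc(-c2oc3cc(OC)cc(OCc4ccccc4)c3c(=O)c2-c2c(OCc3ccccc3)cc3c(c2OCc2ccccc2)[C@@H](O)C[C@@H](c2ccc(OCc4ccccc4)cc2)O3)cc1
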